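## The problem

The target 32 is a sesquilignan made of two halves. One half is a trans-2-aryl-3-hydroxymethyl-7-methoxy-2,3-dihydrobenzofuran, with ring A the guaiacyl group on C2 and ring B the benzo ring. The other half is a γ-butyrolactone joined through a CH2 group from C5 of ring B to its C-alpha, and its C-beta carries a secondary benzylic carbinol bearing the second guaiacyl group (ring C). No ring is shared between the halves, so the task is to join them at an sp3–sp3 bond and to build a 2,3-trans lactone around that bond. There are five stereocentres in two clusters: C2 (S) and C3 (R) of the dihydrobenzofuran, and C-alpha (R), C-beta (R) and the carbinol carbon (R) of the lactone part. The CH2–aryl spacer insulates the clusters, so each needs its own source of absolute configuration. Within the clusters, C3 can be equilibrated trans to C2 while it is alpha to an ester, and a large group on C-beta can steer an electrophile to the opposite face of C-alpha. The carbinol centre sits next to C-beta, but a Felkin–Anh analysis of the corresponding ketone points to the S epimer, so the R configuration has to be imposed by a reagent. The γ-hydroxy lactone translactonises under base (the carbinol oxygen attacks the lactone carbonyl), the carbinol and the C2–O1 bond are para-oxygenated benzylic C–O bonds open to acid ionisation and hydrogenolysis, and the free guaiacyl phenols oxidise easily. The enabling feature is that C-alpha and C-beta are adjacent and trans: C-beta bears a carbon that can arrive as an acyl-anion equivalent and C-alpha bears the ring B benzylic CH2. A 2(5H)-furanone accepts exactly this pattern, a nucleophile at C-beta followed by an electrophile at C-alpha, and a 5-alkoxy group on it is the future lactone OCH2.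

## Retrosynthesis

Target 32 to 31 and 30. The last cuts are O–benzyl and O–silyl bonds. The two phenols are carried as benzyl ethers because they must survive organolithiums, aqueous KOH, a mercury salt and borane. The primary alcohol is carried as a TBS ether because it must not quench the enolate of the key step. Fluoride buffered on the acidic side (30 to 31) and short neutral hydrogenolysis (31 to 32) are chosen because base would translactonise the γ-hydroxy lactone.

Alcohol 30 to ketone 29. Only the carbinol C–H bond is cut. Taking the carbinol back to a ketone is preferred to carrying an oxygenated stereocentre through the coupling: either face can then be addressed, and a wrong epimer can be re-oxidised. The forward step must override the substrate bias, which is asked of a CBS reduction in which the aryl group plays the large substituent.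

Ketone 29 to lactone 28 to acetal lactone 25. The ketone is unmasked from a 1,3-dithiane, and the lactone OCH2 is traced to a menthyl acetal carbon. Saponification, loss of menthol from the hemiacetal (26), borohydride reduction (27) and acid relactonisation are asked to erase the acetal stereocentre after it has done its work, leaving the carbonyl next to C-alpha.

Acetal lactone 25 to dithiane 17, furanone 22 and bromide 14 (key disconnection). The carbinol-carbon–C-beta and C-alpha–CH2 bonds are cut in one step. Cutting the CH2–ring B bond instead would leave C-alpha to be set by protonation. An aldol at C-alpha would put the hydroxyl on the wrong side chain, since the carbinol belongs to the C-beta substituent and must therefore come from the nucleophile. The three precursors are of comparable size and each carries at most two stereocentres. The forward reaction needs 1,4-addition of lithio dithiane 23 anti to the menthyloxy group, and C-alkylation of enolate 24 anti to the new substituent before it reverts.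

Bromide 14 to alcohol 13 to aryl bromide 10 to alcohol 9 to ester 8. The benzylic bromide is too reactive to carry, so the ring B carbon is introduced late from an aryl bromide by lithiation (11), formylation (12) and reduction. An aryl bromide is preferred to an aldehyde or ester placeholder because it survives diazo chemistry, ethoxide and hydride without protection. Silylation of 9 and reduction of 8 are routine.

Trans ester 8 to cis ester 7 to diazo ester 6. The C2–C3 bond is cut, and it forms by intramolecular C–H insertion of a rhodium carbenoid into the benzylic ether C–H bond. This is preferred to an aldol-and-cyclisation route because it makes the ring and the C2 stereocentre catalytically in one step from an acyclic ether. The cis outcome is corrected at C3 by equilibration, which is possible only because C3 is still an ester alpha carbon.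

Diazo ester 6 to iodide 4 and ethyl diazoacetate 5, then 4 to phenol 2 and alcohol 3, then 2 to 1. The aryl–carbon bond C3a–C3 is cut at the carbon–iodine bond, which gives the diazo ester in one step and avoids a multi-step arylacetic acid synthesis. The ether comes from a Mitsunobu reaction, and the iodide from ortho-iodination of commercial 4-bromo-2-methoxyphenol.

Dithiane 17 to aldehyde 15 and dithiol 16; furanone 22 to hydroxybutenolide 19 and (−)-menthol 20; 19 to furfural 18. These are one- and two-step preparations from bulk chemicals. The (5R) acetal 22 should be obtained by crystallisation, with its epimer 21 returned by acid equilibration.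

## Roads not taken

Alternative 1: The cut lies inside the lactone. The diazoacetate A2 of an E-cinnamyl-type alcohol would be decomposed by the chiral dirhodium carboxamidate Rh2(4R-MPPIM)4. Intramolecular cyclopropanation forms C-alpha–C-beta and a temporary C-alpha–carbinol-carbon bond, and gives the bicyclic lactone A1 with the ring C aryl group exo. Opening the aryl-donor, carbonyl-acceptor cyclopropane at the benzylic carbon with an oxygen nucleophile would break the sacrificial bond to give hydroxy lactone A3, and C-alpha would then be alkylated with bromide 14.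
- Merits: the route is catalytic and asymmetric. If the opening runs with clean inversion, the E geometry of the alkene delivers the R carbinol stereospecifically. In this respect it is better than the chosen plan, which has to force that centre against the substrate's bias.
- Weak points: the donor is a para-alkoxyphenyl group, so the opening is likely to have ionised, quinone-methide-like character, which uncouples the carbinol configuration from the cyclopropane. No ketone stage exists to correct it. The alkylation is a separate enolate step on a protected carbinol, and bromide 14 is still needed, so the longest branch is not shortened.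
- Comparison: the chosen plan sets against it two lactone bonds in one flask, a cheap crystalline stereocentre that relays C-alpha and C-beta, and a ketone from which either carbinol epimer can be reached and a wrong one recycled.

Alternative 2: The dihydrobenzofuran is cut at C3a–C3. Aryl iodide A5, an aryl ether of an enantioenriched 1-arylallyl alcohol, would be treated with Bu3SnH and TEMPO. The ring B aryl radical closes 5-exo-trig onto the vinyl group and the nitroxide traps the primary radical, giving A4 with the future CH2OH already oxygenated and the ring B aldehyde masked as a dioxolane.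
- Merits: the conditions are neutral, no diazo compound is needed, the iodophenol is one step from vanillin, and the length is equal to or shorter than steps 1 to 9 here.
- Weak points: C2 must exist before ring closure as an ether that is both allylic and para-alkoxybenzylic. Making it with inversion competes with ionisation and allylic transposition. C3 is then set kinetically by the 2,3-selectivity of the cyclisation, which is not reliably high for 2-aryl groups, and the product has no acidifying group at C3 to allow correction. Stoichiometric tin and an N–O cleavage are added.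
- Comparison: this road addresses only the dihydrobenzofuran half. The chosen plan sets against it two independent controls, a catalyst for C2 and ester equilibration for C3. It pays with diazo chemistry, a rhodium catalyst and the conversion of an aryl bromide into CH2Br.

Alternative 3: The biomimetic road cuts C3–C3a and O1–C2 at the very end. Ag2O would oxidise the feruloyl imide A7 and the ring B phenol of lactone A8 to radicals that pair C3 with C3a. The ring B phenol oxygen then adds to the ring A quinone methide to close the dihydrofuran of A6, with the oxazolidinone (of the handedness that delivers the 2S,3S ring) biasing the face.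
- Merits: it is the most convergent plan, it forms two bonds and a ring on unprotected phenols, and A8 needs only a simple vanillyl-type electrophile. On step count it is clearly better than the chosen plan.
- Weak points: the feruloyl radical dimerises readily, while the para-alkyl guaiacol partner is harder to oxidise and, once oxidised, can lose a benzylic hydrogen at the linker CH2. Precious late-stage lactone would be consumed unselectively. Facial control of an open radical pairing by a remote auxiliary is moderate at best. The imide would then have to be reduced to CH2OH beside a lactone of similar reactivity in a base-sensitive γ-hydroxy lactone.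
- Comparison: the chosen plan spends more steps, but each of the five stereocentres has its own adjustable control, and no step must discriminate between two radicals or two acyl groups.

Key step: step 13

Remark on the chemistry: the facial sense of the dirhodium catalyst in step 4 is assigned by analogy with benzylic ether insertions of this ligand class. The (R)-tert-leucine-derived catalyst is taken to give the (2S) ether carbon; if the sense proved opposite, the mirror-image catalyst would be used with no other change.

Shorthand in names: BnV = 4-benzyloxy-3-methoxyphenyl; DBF = the (2S,3R)-2-(BnV)-3-[(tert-butyldimethylsilyloxy)methyl]-7-methoxy-2,3-dihydrobenzofuran-5-yl group; Men = (1R,2S,5R)-2-isopropyl-5-methylcyclohexyl.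

Step 1
Reactants: 1 4-bromo-2-methoxyphenol
Product: 2 4-bromo-2-iodo-6-methoxyphenol
Conditions: I2, KI, NaHCO3, THF/H2O, rt
Reagents that add atoms: iodine, [I][I]
Why: Electrophilic iodination of a phenol under weakly basic conditions goes ortho or para to the hydroxyl; para is blocked by bromine and one ortho position by methoxy, so only C6 is open.

Step 2
Reactants: 2 4-bromo-2-iodo-6-methoxyphenol; 3 (4-benzyloxy-3-methoxyphenyl)methanol
Product: 4 2-[(BnV)methoxy]-5-bromo-1-iodo-3-methoxybenzene
Conditions: PPh3, DIAD, THF, 0 °C to rt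
Reagents that add atoms: none
Why: Mitsunobu etherification of an acidic phenol with a primary benzylic alcohol; no stereocentre is involved and both aryl halides are inert.

Step 3
Reactants: 4 2-[(BnV)methoxy]-5-bromo-1-iodo-3-methoxybenzene; 5 ethyl diazoacetate
Product: 6 ethyl 2-{2-[(BnV)methoxy]-5-bromo-3-methoxyphenyl}-2-diazoacetate
Conditions: Pd(PPh3)4 (5 mol%), Ag2CO3, Et3N, toluene, rt
Reagents that add atoms: none
Why: Palladium-catalysed cross-coupling of an aryl iodide with a diazoacetate with retention of the diazo group (oxidative addition of zerovalent palladium into the carbon–iodine bond, attack of the diazo carbon, reductive elimination); at room temperature the iodide should react well ahead of the bromide.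

Step 4
Reactants: 6 ethyl 2-{2-[(BnV)methoxy]-5-bromo-3-methoxyphenyl}-2-diazoacetate
Product: 7 ethyl (2S,3R)-2-(BnV)-5-bromo-7-methoxy-2,3-dihydrobenzofuran-3-carboxylate (2,3-cis)
Conditions: Rh2(R-PTTL)4 (1 mol%; dirhodium tetrakis[N-phthaloyl-(R)-tert-leucinate]), toluene, −78 °C
Reagents that add atoms: none
Why: Intramolecular 1,5 C–H insertion of a donor/acceptor rhodium carbenoid into the ether benzylic C–H bond, activated by the adjacent oxygen and the electron-rich ring; it forms C2–C3, closes the dihydrofuran with cis geometry through a concerted three-centre transition state, and C2 is set by the chiral carboxylate ligands.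

Step 5
Reactants: 7 ethyl (2S,3R)-2-(BnV)-5-bromo-7-methoxy-2,3-dihydrobenzofuran-3-carboxylate (2,3-cis)
Product: 8 ethyl (2S,3S)-2-(BnV)-5-bromo-7-methoxy-2,3-dihydrobenzofuran-3-carboxylate (2,3-trans)
Conditions: NaOEt (0.2 equiv), EtOH, rt
Reagents that add atoms: none
Why: Base-mediated epimerisation of the ester alpha carbon C3 to the more stable 2,3-trans isomer; C2 is not acidic and keeps its configuration, and ethoxide in ethanol avoids ester exchange.

Step 6
Reactants: 8 ethyl (2S,3S)-2-(BnV)-5-bromo-7-methoxy-2,3-dihydrobenzofuran-3-carboxylate (2,3-trans)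
Product: 9 [(2S,3R)-2-(BnV)-5-bromo-7-methoxy-2,3-dihydrobenzofuran-3-yl]methanol
Conditions: i-Bu2AlH (2.5 equiv), CH2Cl2, −78 to 0 °C; aq. potassium sodium tartrate (KNaC4H4O6)
Reagents that add atoms: none
Why: Ester reduction by a dialkylaluminium hydride, which leaves the aryl bromide, the benzyl ether and both stereocentres untouched; the alcohol should be recrystallised here to raise the enantiomeric purity.

Step 7
Reactants: 9 [(2S,3R)-2-(BnV)-5-bromo-7-methoxy-2,3-dihydrobenzofuran-3-yl]methanol
Product: 10 (2S,3R)-2-(BnV)-5-bromo-3-[(tert-butyldimethylsilyloxy)methyl]-7-methoxy-2,3-dihydrobenzofuran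
Conditions: TBSCl, imidazole, CH2Cl2, rt
Reagents that add atoms: tert-butyldimethylsilyl chloride, C[Si](C)(Cl)C(C)(C)C
Why: Standard silylation of a primary alcohol; the TBS ether should withstand organolithiums, aqueous KOH and the buffered mercury salt used later.

Step 8
Reactants: 10 (2S,3R)-2-(BnV)-5-bromo-3-[(tert-butyldimethylsilyloxy)methyl]-7-methoxy-2,3-dihydrobenzofuran
Product: 13 DBF-methanol (the 5-hydroxymethyl compound), via aryllithium 11 (not isolated), via aldehyde 12 (not isolated)
Conditions: n-BuLi, THF, −78 °C; DMF, −78 to 0 °C; then MeOH, NaBH4, 0 °C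
Reagents that add atoms: N,N-dimethylformamide, CN(C)C=O
Why: Bromine–lithium exchange is faster at −78 °C than any deprotonation, the aryllithium is formylated by DMF, and the aldehyde released on adding methanol is reduced in the same flask by borohydride.

Step 9
Reactants: 13 DBF-methanol
Product: 14 DBF-methyl bromide, i.e. (2S,3R)-2-(BnV)-5-(bromomethyl)-3-[(tert-butyldimethylsilyloxy)methyl]-7-methoxy-2,3-dihydrobenzofuran
Conditions: CBr4, PPh3, CH2Cl2, 0 °C; used at once
Reagents that add atoms: tetrabromomethane, BrC(Br)(Br)Br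
Why: Appel bromination of a primary benzylic alcohol under neutral conditions that spare the silyl ether and the acid-sensitive C2–O1 bond.

Step 10
Reactants: 15 4-benzyloxy-3-methoxybenzaldehyde; 16 propane-1,3-dithiol
Product: 17 2-(BnV)-1,3-dithiane
Conditions: BF3·OEt2 (cat.), CH2Cl2, 0 °C to rt
Reagents that add atoms: none
Why: Lewis-acid-catalysed thioacetalisation of an aromatic aldehyde; it turns the future carbinol carbon into an acyl-anion equivalent.

Step 11
Reactants: 18 furfural
Product: 19 5-hydroxyfuran-2(5H)-one (racemic)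
Conditions: O2, visible light, rose bengal (cat.), MeOH, rt
Reagents that add atoms: oxygen, O=O
Why: Dye-sensitised photooxygenation: singlet oxygen adds [4+2] across the furan, and methanolysis of the endoperoxide expels the formyl carbon as methyl formate to leave the hydroxybutenolide.

Step 12
Reactants: 19 5-hydroxyfuran-2(5H)-one; 20 (−)-menthol
Product: 22 (5R)-5-(Men-oxy)furan-2(5H)-one, via (5S)-epimer 21 (not isolated)
Conditions: TsOH·H2O (cat.), toluene, reflux, Dean–Stark; crystallisation from hexane; mother liquor re-equilibrated with TsOH and crystallised again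
Reagents that add atoms: none
Why: Acid-catalysed acetalisation through the oxocarbenium ion gives both C5 epimers, which interconvert under acid; the (5R) epimer should crystallise, so C5 is set by crystallisation-driven equilibration with menthol as the only chiral input.

Step 13
Reactants: 17 2-(BnV)-1,3-dithiane; 22 (5R)-5-(Men-oxy)furan-2(5H)-one; 14 DBF-methyl bromide
Product: 25 (3R,4R,5R)-3-(DBF-methyl)-4-[2-(BnV)-1,3-dithian-2-yl]-5-(Men-oxy)dihydrofuran-2(3H)-one, via 2-lithio-1,3-dithiane 23 (not isolated), via lithium enolate 24 (not isolated)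
Conditions: 17, n-BuLi, THF, −30 °C; 22, −78 °C; then 14 (limiting), DMPU, −78 to −30 °C
Reagents that add atoms: none
Why: Deprotonation of 17 gives the soft, sulfur-stabilised benzylic anion 23, which adds 1,4 to the butenolide 22 to form the carbinol-carbon–C-beta bond and the lithium enolate 24; the enolate then displaces bromide from 14 in an SN2 C-alkylation that forms the C-alpha–CH2 bond. The closest known reaction type is the tandem conjugate addition of lithiated aryl dithianes to 5-alkoxy-2(5H)-furanones followed by benzylation of the enolate, as used for dibenzylbutyrolactone lignans. No ring is closed. C-beta is controlled by the acetal carbon C5, whose menthyloxy group shields one face so that the nucleophile enters anti to it. C-alpha is controlled by C-beta, whose quaternary dithianyl group sends the electrophile to the opposite face and gives the trans lactone. The step needs 1,4- over 1,2-addition, secured by the delocalised aryl dithiane anion in THF at low temperature. It also needs C- over O-alkylation and trapping before retro-addition, secured by the reactive benzylic bromide, the lithium counter-ion, DMPU and keeping the mixture cold. Any minor enantiomer of 14 would appear as a diastereomer of 25 and should be removed at this stage.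

Step 14
Reactants: 25 (3R,4R,5R)-3-(DBF-methyl)-4-[2-(BnV)-1,3-dithian-2-yl]-5-(Men-oxy)dihydrofuran-2(3H)-one
Product: 28 (3R,4R)-3-(DBF-methyl)-4-[2-(BnV)-1,3-dithian-2-yl]dihydrofuran-2(3H)-one, via aldehyde carboxylate 26 (not isolated), via hydroxy acid 27 (not isolated)
Conditions: KOH, NaBH4, THF/EtOH/H2O, rt; then 1 M HCl to pH 3, 0 °C to rt
Reagents that add atoms: potassium hydroxide, [K+].[OH-] (its oxygen enters the carboxyl group and can remain in the lactone carbonyl)
Why: Saponification opens the lactone, the hemiacetal sheds menthoxide to give 26, borohydride reduces only the aldehyde (the carboxylate is inert) to 27, and acid closes the γ-lactone so that the former acetal carbon becomes the OCH2 group; the trans arrangement is the stable one and the aldehyde is reduced as it forms.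

Step 15
Reactants: 28 (3R,4R)-3-(DBF-methyl)-4-[2-(BnV)-1,3-dithian-2-yl]dihydrofuran-2(3H)-one
Product: 29 (3R,4R)-4-(4-benzyloxy-3-methoxybenzoyl)-3-(DBF-methyl)dihydrofuran-2(3H)-one
Conditions: Hg(ClO4)2·3H2O, CaCO3, THF/H2O, 0 °C to rt
Reagents that add atoms: water, O
Why: Thioacetal hydrolysis promoted by a thiophilic divalent mercury salt with CaCO3 as buffer; the near-neutral medium should leave the silyl ether, the lactone and the epimerisable C-beta untouched.

Step 16
Reactants: 29 (3R,4R)-4-(4-benzyloxy-3-methoxybenzoyl)-3-(DBF-methyl)dihydrofuran-2(3H)-one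
Product: 30 (3R,4R)-4-[(R)-(BnV)(hydroxy)methyl]-3-(DBF-methyl)dihydrofuran-2(3H)-one
Conditions: (S)-2-methyl-CBS-oxazaborolidine (0.5 equiv), BH3·SMe2, THF, −20 °C; MeOH quench
Reagents that add atoms: none
Why: CBS reduction of an aryl alkyl ketone: with the aryl group as the large substituent the (S)-oxazaborolidine delivers hydride to the face that gives the R carbinol, overriding the Felkin–Anh preference of the substrate; the lactone is not reduced by borane at this temperature.

Step 17
Reactants: 30 (3R,4R)-4-[(R)-(BnV)(hydroxy)methyl]-3-(DBF-methyl)dihydrofuran-2(3H)-one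
Product: 31 (3R,4R)-4-[(R)-(BnV)(hydroxy)methyl]-3-{[(2S,3R)-2-(BnV)-3-(hydroxymethyl)-7-methoxy-2,3-dihydrobenzofuran-5-yl]methyl}dihydrofuran-2(3H)-one
Conditions: HF·pyridine, pyridine, THF, 0 °C to rt
Reagents that add atoms: none
Why: Fluoride cleavage of a primary TBS ether in a buffered, slightly acidic medium, which forms no alkoxide next to the lactone and so should avoid translactonisation and ionisation of the benzylic carbinol.

Step 18
Reactants: 31 (3R,4R)-4-[(R)-(BnV)(hydroxy)methyl]-3-{[(2S,3R)-2-(BnV)-3-(hydroxymethyl)-7-methoxy-2,3-dihydrobenzofuran-5-yl]methyl}dihydrofuran-2(3H)-one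
Product: 32 (3R,4R)-4-[(R)-hydroxy(4-hydroxy-3-methoxyphenyl)methyl]-3-{[(2S,3R)-2-(4-hydroxy-3-methoxyphenyl)-3-(hydroxymethyl)-7-methoxy-2,3-dihydrobenzofuran-5-yl]methyl}dihydrofuran-2(3H)-one (target)
Conditions: H2 (1 atm), 10% Pd/C, EtOAc, rt; stopped at full debenzylation
Reagents that add atoms: none
Why: Hydrogenolysis of aryl benzyl ethers on palladium is much faster in neutral ethyl acetate than cleavage of the benzylic carbinol or the C2–O1 bond, so a short reaction should free both phenols only.

## Compound list

1 | 4-bromo-2-methoxyphenol | COc1cc(Br)ccc1O | starting material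
2 | 4-bromo-2-iodo-6-methoxyphenol | COc1cc(Br)cc(I)c1O | intermediate
3 | (4-benzyloxy-3-methoxyphenyl)methanol | COc1cc(CO)ccc1OCc1ccccc1 | starting material
4 | 2-[(4-benzyloxy-3-methoxyphenyl)methoxy]-5-bromo-1-iodo-3-methoxybenzene | COc1cc(COc2c(I)cc(Br)cc2OC)ccc1OCc1ccccc1 | intermediate
5 | ethyl diazoacetate | CCOC(=O)C=[N+]=[N-] | starting material
6 | ethyl 2-{2-[(4-benzyloxy-3-methoxyphenyl)methoxy]-5-bromo-3-methoxyphenyl}-2-diazoacetate | CCOC(=O)C(=[N+]=[N-])c1cc(Br)cc(OC)c1OCc1ccc(OCc2ccccc2)c(OC)c1 | intermediate
7 | ethyl (2S,3R)-2-(4-benzyloxy-3-methoxyphenyl)-5-bromo-7-methoxy-2,3-dihydrobenzofuran-3-carboxylate (cis) | COc1cc([C@H]2Oc3c(OC)cc(Br)cc3[C@H]2C(=O)OCC)ccc1OCc1ccccc1 | intermediate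
8 | ethyl (2S,3S)-2-(4-benzyloxy-3-methoxyphenyl)-5-bromo-7-methoxy-2,3-dihydrobenzofuran-3-carboxylate (trans) | COc1cc([C@H]2Oc3c(OC)cc(Br)cc3[C@@H]2C(=O)OCC)ccc1OCc1ccccc1 | intermediate
9 | [(2S,3R)-2-(4-benzyloxy-3-methoxyphenyl)-5-bromo-7-methoxy-2,3-dihydrobenzofuran-3-yl]methanol | COc1cc([C@H]2Oc3c(OC)cc(Br)cc3[C@@H]2CO)ccc1OCc1ccccc1 | intermediate
10 | (2S,3R)-2-(4-benzyloxy-3-methoxyphenyl)-5-bromo-3-[(tert-butyldimethylsilyloxy)methyl]-7-methoxy-2,3-dihydrobenzofuran | COc1cc([C@H]2Oc3c(OC)cc(Br)cc3[C@@H]2CO[Si](C)(C)C(C)(C)C)ccc1OCc1ccccc1 | intermediate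
11 | 5-lithio derivative of 10 (aryllithium) | COc1cc([C@H]2Oc3c(OC)cc([Li])cc3[C@@H]2CO[Si](C)(C)C(C)(C)C)ccc1OCc1ccccc1 | intermediate (not isolated)
12 | (2S,3R)-2-(4-benzyloxy-3-methoxyphenyl)-3-[(tert-butyldimethylsilyloxy)methyl]-7-methoxy-2,3-dihydrobenzofuran-5-carbaldehyde | COc1cc([C@H]2Oc3c(OC)cc(C=O)cc3[C@@H]2CO[Si](C)(C)C(C)(C)C)ccc1OCc1ccccc1 | intermediate (not isolated)
13 | {(2S,3R)-2-(4-benzyloxy-3-methoxyphenyl)-3-[(tert-butyldimethylsilyloxy)methyl]-7-methoxy-2,3-dihydrobenzofuran-5-yl}methanol | COc1cc([C@H]2Oc3c(OC)cc(CO)cc3[C@@H]2CO[Si](C)(C)C(C)(C)C)ccc1OCc1ccccc1 | intermediate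
14 | (2S,3R)-2-(4-benzyloxy-3-methoxyphenyl)-5-(bromomethyl)-3-[(tert-butyldimethylsilyloxy)methyl]-7-methoxy-2,3-dihydrobenzofuran | COc1cc([C@H]2Oc3c(OC)cc(CBr)cc3[C@@H]2CO[Si](C)(C)C(C)(C)C)ccc1OCc1ccccc1 | intermediate
15 | 4-benzyloxy-3-methoxybenzaldehyde | COc1cc(C=O)ccc1OCc1ccccc1 | starting material
16 | propane-1,3-dithiol | SCCCS | starting material
17 | 2-(4-benzyloxy-3-methoxyphenyl)-1,3-dithiane | COc1cc(C2SCCCS2)ccc1OCc1ccccc1 | intermediate
18 | furfural | O=Cc1ccco1 | starting material
19 | 5-hydroxyfuran-2(5H)-one (racemic) | O=C1C=CC(O)O1 | intermediate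
20 | (−)-menthol, (1R,2S,5R)-2-isopropyl-5-methylcyclohexanol | C[C@@H]1CC[C@H]([C@@H](C1)O)C(C)C | starting material
21 | (5S)-5-[(1R,2S,5R)-menthyloxy]furan-2(5H)-one | O=C1C=C[C@@H](O[C@@H]2C[C@H](C)CC[C@H]2C(C)C)O1 | intermediate (not isolated)
22 | (5R)-5-[(1R,2S,5R)-menthyloxy]furan-2(5H)-one | O=C1C=C[C@H](O[C@@H]2C[C@H](C)CC[C@H]2C(C)C)O1 | intermediate
23 | 2-lithio-2-(4-benzyloxy-3-methoxyphenyl)-1,3-dithiane | COc1cc(C2([Li])SCCCS2)ccc1OCc1ccccc1 | intermediate (not isolated)
24 | lithium enolate of (4R,5R)-4-[2-(4-benzyloxy-3-methoxyphenyl)-1,3-dithian-2-yl]-5-menthyloxydihydrofuran-2(3H)-one | [Li]OC1=C[C@@H](C2(SCCCS2)c2ccc(OCc3ccccc3)c(OC)c2)[C@H](O[C@@H]2C[C@H](C)CC[C@H]2C(C)C)O1 | intermediate (not isolated)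
25 | (3R,4R,5R)-3-(DBF-methyl)-4-[2-(4-benzyloxy-3-methoxyphenyl)-1,3-dithian-2-yl]-5-[(1R,2S,5R)-menthyloxy]dihydrofuran-2(3H)-one | COc1cc([C@H]2Oc3c(OC)cc(C[C@H]4C(=O)O[C@@H](O[C@@H]5C[C@H](C)CC[C@H]5C(C)C)[C@@H]4C4(SCCCS4)c4ccc(OCc5ccccc5)c(OC)c4)cc3[C@@H]2CO[Si](C)(C)C(C)(C)C)ccc1OCc1ccccc1 | intermediate
26 | potassium (2R,3R)-2-(DBF-methyl)-3-[2-(4-benzyloxy-3-methoxyphenyl)-1,3-dithian-2-yl]-4-oxobutanoate | COc1cc([C@H]2Oc3c(OC)cc(C[C@@H](C(=O)[O-])[C@H](C=O)C4(SCCCS4)c4ccc(OCc5ccccc5)c(OC)c4)cc3[C@@H]2CO[Si](C)(C)C(C)(C)C)ccc1OCc1ccccc1.[K+] | intermediate (not isolated)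
27 | (2R,3R)-2-(DBF-methyl)-3-[2-(4-benzyloxy-3-methoxyphenyl)-1,3-dithian-2-yl]-4-hydroxybutanoic acid | COc1cc([C@H]2Oc3c(OC)cc(C[C@@H](C(=O)O)[C@H](CO)C4(SCCCS4)c4ccc(OCc5ccccc5)c(OC)c4)cc3[C@@H]2CO[Si](C)(C)C(C)(C)C)ccc1OCc1ccccc1 | intermediate (not isolated)
28 | (3R,4R)-3-(DBF-methyl)-4-[2-(4-benzyloxy-3-methoxyphenyl)-1,3-dithian-2-yl]dihydrofuran-2(3H)-one | COc1cc([C@H]2Oc3c(OC)cc(C[C@H]4C(=O)OC[C@@H]4C4(SCCCS4)c4ccc(OCc5ccccc5)c(OC)c4)cc3[C@@H]2CO[Si](C)(C)C(C)(C)C)ccc1OCc1ccccc1 | intermediate
29 | (3R,4R)-4-(4-benzyloxy-3-methoxybenzoyl)-3-(DBF-methyl)dihydrofuran-2(3H)-one | COc1cc([C@H]2Oc3c(OC)cc(C[C@H]4C(=O)OC[C@@H]4C(=O)c4ccc(OCc5ccccc5)c(OC)c4)cc3[C@@H]2CO[Si](C)(C)C(C)(C)C)ccc1OCc1ccccc1 | intermediate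
30 | (3R,4R)-4-[(R)-(4-benzyloxy-3-methoxyphenyl)(hydroxy)methyl]-3-(DBF-methyl)dihydrofuran-2(3H)-one | COc1cc([C@H]2Oc3c(OC)cc(C[C@H]4C(=O)OC[C@@H]4[C@@H](O)c4ccc(OCc5ccccc5)c(OC)c4)cc3[C@@H]2CO[Si](C)(C)C(C)(C)C)ccc1OCc1ccccc1 | intermediate
31 | (3R,4R)-4-[(R)-(4-benzyloxy-3-methoxyphenyl)(hydroxy)methyl]-3-{[(2S,3R)-2-(4-benzyloxy-3-methoxyphenyl)-3-(hydroxymethyl)-7-methoxy-2,3-dihydrobenzofuran-5-yl]methyl}dihydrofuran-2(3H)-one | COc1cc([C@H]2Oc3c(OC)cc(C[C@H]4C(=O)OC[C@@H]4[C@@H](O)c4ccc(OCc5ccccc5)c(OC)c4)cc3[C@@H]2CO)ccc1OCc1ccccc1 | intermediate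
32 | (3R,4R)-4-[(R)-hydroxy(4-hydroxy-3-methoxyphenyl)methyl]-3-{[(2S,3R)-2-(4-hydroxy-3-methoxyphenyl)-3-(hydroxymethyl)-7-methoxy-2,3-dihydrobenzofuran-5-yl]methyl}dihydrofuran-2(3H)-one | COc1cc([C@H]2Oc3c(OC)cc(C[C@H]4C(=O)OC[C@@H]4[C@@H](O)c4ccc(O)c(OC)c4)cc3[C@@H]2CO)ccc1O | target

## Step count and least certain steps

Total: 18 steps. Longest linear sequence: 15 steps (steps 1 to 9, then 13 to 18).

Step 13 (key step). The likeliest failure is slow C-alkylation of the hindered enolate 24 by the bulky, electron-rich bromide 14, so that retro-addition or proton quench takes over on warming; the bromide may also ionise. Fallback: the two bonds are made in separate operations. From 17 and 22 the enolate 24 is quenched with NH4Cl to give the conjugate adduct (4R,5R)-4-[2-(BnV)-1,3-dithian-2-yl]-5-(Men-oxy)dihydrofuran-2(3H)-one F1. Bromide 14 is turned by NaI in acetone into DBF-methyl iodide F2. F1 is deprotonated with LiHMDS in THF/DMPU at −78 °C and alkylated with F2, which returns to the route at 25.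

Step 3. Coupling of an ortho-alkoxy, electron-rich aryl iodide with the diazoacetate may be slow, allowing diazo decomposition or some reaction at the carbon–bromine bond. Fallback: from 4, a Negishi-type coupling with the Reformatsky reagent BrZnCH2CO2Et under Pd(PPh3)4 catalysis gives the arylacetate ethyl 2-{2-[(BnV)methoxy]-5-bromo-3-methoxyphenyl}acetate F3. Diazo transfer with 4-acetamidobenzenesulfonyl azide and DBU then returns to the route at 6.

Step 4. Facial selectivity may be poor with the extra ortho-methoxy group and the ethyl ester, and oxonium ylide formation with benzyl shift may compete with insertion. Fallback: resolution instead of asymmetric catalysis.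
- From 6, achiral Rh2(OAc)4 gives the cis ester as a racemate, 7 together with its enantiomer F4.
- Steps 5 and 6 then give 8 with its enantiomer F5, and 9 with its enantiomer F6.
- Lipase-catalysed acetylation with vinyl acetate acylates one enantiomer of the primary alcohol.
- If F6 is acylated, giving acetate F7, unreacted 9 is collected directly.
- If 9 is acylated, its acetate F8 is separated and cleaved with K2CO3 in MeOH.
- Either way the route is rejoined at 9.

Step 16. Reagent control may not overcome the substrate's Felkin–Anh bias, giving carbinol epimer mixtures; the bulky alpha-branched alkyl group could also erode the catalyst's aryl/alkyl discrimination. Fallback: substrate control followed by inversion. From 29, LiBH(s-Bu)3 (L-Selectride) at −78 °C should give the (S)-carbinol F9. Mitsunobu reaction with chloroacetic acid (PPh3, DIAD) gives the inverted (R)-chloroacetate F10. Thiourea with NaHCO3 in EtOH removes the chloroacetyl group under near-neutral conditions and returns to the route at 30.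

Step 18. Over-reduction is the risk: hydrogenolysis of the para-oxygenated benzylic carbinol or of the C2–O1 bond, or catalyst poisoning by sulfur traces that forces harsher conditions. Fallback: the protecting groups are exchanged before the carbinol exists.
- From 29, hydrogenolysis (H2, Pd/C) gives the bisphenol ketone F11.
- TBSCl and imidazole give the tris-silyl ketone F12.
- The CBS reduction of step 16 gives the tris-silyl (R)-carbinol F13.
- HF·pyridine removes all three silyl groups and rejoins the route at 32.

## Further compounds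

F1 | step 13 | (4R,5R)-4-[2-(4-benzyloxy-3-methoxyphenyl)-1,3-dithian-2-yl]-5-[(1R,2S,5R)-menthyloxy]dihydrofuran-2(3H)-one | O=C1C[C@@H](C2(SCCCS2)c2ccc(OCc3ccccc3)c(OC)c2)[C@H](O[C@@H]2C[C@H](C)CC[C@H]2C(C)C)O1
F2 | step 13 | (2S,3R)-2-(4-benzyloxy-3-methoxyphenyl)-3-[(tert-butyldimethylsilyloxy)methyl]-5-(iodomethyl)-7-methoxy-2,3-dihydrobenzofuran | COc1cc([C@H]2Oc3c(OC)cc(CI)cc3[C@@H]2CO[Si](C)(C)C(C)(C)C)ccc1OCc1ccccc1
F3 | step 3 | ethyl 2-{2-[(4-benzyloxy-3-methoxyphenyl)methoxy]-5-bromo-3-methoxyphenyl}acetate | CCOC(=O)Cc1cc(Br)cc(OC)c1OCc1ccc(OCc2ccccc2)c(OC)c1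
F4 | step 4 | ethyl (2R,3S)-2-(4-benzyloxy-3-methoxyphenyl)-5-bromo-7-methoxy-2,3-dihydrobenzofuran-3-carboxylate (cis, enantiomer of 7) | COc1cc([C@@H]2Oc3c(OC)cc(Br)cc3[C@@H]2C(=O)OCC)ccc1OCc1ccccc1
F5 | step 4 | ethyl (2R,3R)-2-(4-benzyloxy-3-methoxyphenyl)-5-bromo-7-methoxy-2,3-dihydrobenzofuran-3-carboxylate (trans, enantiomer of 8) | COc1cc([C@@H]2Oc3c(OC)cc(Br)cc3[C@H]2C(=O)OCC)ccc1OCc1ccccc1
F6 | step 4 | [(2R,3S)-2-(4-benzyloxy-3-methoxyphenyl)-5-bromo-7-methoxy-2,3-dihydrobenzofuran-3-yl]methanol (enantiomer of 9) | COc1cc([C@@H]2Oc3c(OC)cc(Br)cc3[C@H]2CO)ccc1OCc1ccccc1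
F7 | step 4 | [(2R,3S)-2-(4-benzyloxy-3-methoxyphenyl)-5-bromo-7-methoxy-2,3-dihydrobenzofuran-3-yl]methyl acetate | COc1cc([C@@H]2Oc3c(OC)cc(Br)cc3[C@H]2COC(C)=O)ccc1OCc1ccccc1
F8 | step 4 | [(2S,3R)-2-(4-benzyloxy-3-methoxyphenyl)-5-bromo-7-methoxy-2,3-dihydrobenzofuran-3-yl]methyl acetate | COc1cc([C@H]2Oc3c(OC)cc(Br)cc3[C@@H]2COC(C)=O)ccc1OCc1ccccc1
F9 | step 16 | (3R,4R)-4-[(S)-(4-benzyloxy-3-methoxyphenyl)(hydroxy)methyl]-3-(DBF-methyl)dihydrofuran-2(3H)-one | COc1cc([C@H]2Oc3c(OC)cc(C[C@H]4C(=O)OC[C@@H]4[C@H](O)c4ccc(OCc5ccccc5)c(OC)c4)cc3[C@@H]2CO[Si](C)(C)C(C)(C)C)ccc1OCc1ccccc1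
F10 | step 16 | (R)-(4-benzyloxy-3-methoxyphenyl)[(3R,4R)-4-(DBF-methyl)-5-oxotetrahydrofuran-3-yl]methyl chloroacetate | COc1cc([C@H]2Oc3c(OC)cc(C[C@H]4C(=O)OC[C@@H]4[C@@H](OC(=O)CCl)c4ccc(OCc5ccccc5)c(OC)c4)cc3[C@@H]2CO[Si](C)(C)C(C)(C)C)ccc1OCc1ccccc1
F11 | step 18 | (3R,4R)-4-(4-hydroxy-3-methoxybenzoyl)-3-{[(2S,3R)-3-[(tert-butyldimethylsilyloxy)methyl]-2-(4-hydroxy-3-methoxyphenyl)-7-methoxy-2,3-dihydrobenzofuran-5-yl]methyl}dihydrofuran-2(3H)-one | COc1cc([C@H]2Oc3c(OC)cc(C[C@H]4C(=O)OC[C@@H]4C(=O)c4ccc(O)c(OC)c4)cc3[C@@H]2CO[Si](C)(C)C(C)(C)C)ccc1O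
F12 | step 18 | tris(tert-butyldimethylsilyl) ether of F11 (both phenols and the primary alcohol silylated, ketone) | COc1cc([C@H]2Oc3c(OC)cc(C[C@H]4C(=O)OC[C@@H]4C(=O)c4ccc(O[Si](C)(C)C(C)(C)C)c(OC)c4)cc3[C@@H]2CO[Si](C)(C)C(C)(C)C)ccc1O[Si](C)(C)C(C)(C)C
F13 | step 18 | tris(tert-butyldimethylsilyl) ether of 32 with free (R)-carbinol | COc1cc([C@H]2Oc3c(OC)cc(C[C@H]4C(=O)OC[C@@H]4[C@@H](O)c4ccc(O[Si](C)(C)C(C)(C)C)c(OC)c4)cc3[C@@H]2CO[Si](C)(C)C(C)(C)C)ccc1O[Si](C)(C)C(C)(C)C
A1 | alternative 1 | exo-6-(4-benzyloxy-3-methoxyphenyl)-3-oxabicyclo[3.1.0]hexan-2-one (single enantiomer) | O=C1OC[C@@H]2[C@@H](c3ccc(OCc4ccccc4)c(OC)c3)[C@H]12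
A2 | alternative 1 | (E)-3-(4-benzyloxy-3-methoxyphenyl)prop-2-en-1-yl diazoacetate | COc1cc(/C=C/COC(=O)C=[N+]=[N-])ccc1OCc1ccccc1
A3 | alternative 1 | (4R)-4-[(R)-(4-benzyloxy-3-methoxyphenyl)(hydroxy)methyl]dihydrofuran-2(3H)-one | O=C1OC[C@@H](C1)[C@@H](O)c1ccc(OCc2ccccc2)c(OC)c1
A4 | alternative 2 | (2S,3R)-2-(4-benzyloxy-3-methoxyphenyl)-5-(1,3-dioxolan-2-yl)-7-methoxy-3-[(2,2,6,6-tetramethylpiperidin-1-yloxy)methyl]-2,3-dihydrobenzofuran | COc1cc([C@H]2Oc3c(OC)cc(C4OCCO4)cc3[C@@H]2CON2C(C)(C)CCCC2(C)C)ccc1OCc1ccccc1
A5 | alternative 2 | 2-(4-{[(1S)-1-(4-benzyloxy-3-methoxyphenyl)prop-2-en-1-yl]oxy}-3-iodo-5-methoxyphenyl)-1,3-dioxolane | COc1cc([C@H](C=C)Oc2c(I)cc(C3OCCO3)cc2OC)ccc1OCc1ccccc1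
A6 | alternative 3 | trans-dihydrobenzofuran of the full skeleton with C3 acyl 4-benzyloxazolidin-2-one, ring C O-benzyl, ring A phenol free | COc1cc([C@H]2Oc3c(OC)cc(C[C@H]4C(=O)OC[C@@H]4[C@@H](O)c4ccc(OCc5ccccc5)c(OC)c4)cc3[C@@H]2C(=O)N2C(Cc3ccccc3)COC2=O)ccc1O
A7 | alternative 3 | 4-benzyl-3-[(E)-3-(4-hydroxy-3-methoxyphenyl)prop-2-enoyl]oxazolidin-2-one (single enantiomer; the SMILES of A6 and A7 omit the configuration of the auxiliary) | COc1cc(/C=C/C(=O)N2C(Cc3ccccc3)COC2=O)ccc1O
A8 | alternative 3 | (3R,4R)-4-[(R)-(4-benzyloxy-3-methoxyphenyl)(hydroxy)methyl]-3-(4-hydroxy-3-methoxybenzyl)dihydrofuran-2(3H)-one | COc1cc(C[C@H]2C(=O)OC[C@@H]2[C@@H](O)c2ccc(OCc3ccccc3)c(OC)c2)ccc1O
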